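In a one-step world the charge turns first order into target, the percentage curve is the same at any loading, and it climbs to 100 %.

| flask | solid substrate | remark | time |
|---|---|---|---|
| midnight | 0.23 M | run made earlier |  |
| winter | 0.55 M | run made earlier |  |
| dawn | 1.6 M | run made earlier |  |
| Tuesday's | 0.20 M |  | 1.5 h |
| Thursday's | 0.40 M |  | 1.5 h |
| Monday's | 0.80 M |  | 1.5 h |
| Wednesday's | 1.5 M |  | 1.5 h |

| run | time / min | target / % |
|---|---|---|
| midnight | 4.00 | 5 |
| midnight | 6.00 | 8 |
| midnight | 12.0 | 18 |
| midnight | 25.0 | 38 |
| midnight | 50.0 | 53 |
| winter | 4.00 | 0 |
| winter | 6.00 | 3 |
| winter | 12.0 | 16 |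
| winter | 25.0 | 38 |
| winter | 50.0 | 56 |
| dawn | 4.00 | 0 |
| dawn | 12.0 | 13 |
| dawn | 20.0 | 33 |
| dawn | 30.0 | 43 |
| dawn | 50.0 | 52 |

(scatter of a reading: 2 percentage points)

- as a solid, counted per litre of solution: solid substrate
- the earlier runs were read with a standard deviation of 2 percentage points
- at the start none of the solid substrate is in solution
- "hardly changes" means that all values lie within two and a half points (for a concentration: within two and a half percent of the largest)

- [target] at the end for Tuesday's, Thursday's, Monday's, Wednesday's, in this order
- the course of these numbers from the first flask to the last (rises all the way / rises, then falls / hardly changes / falls all the way / falls, then rises)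

One part of that picture stands late in the runs: at 50.0 min the readings are 53 %, 56 % and 52 % for charges of 0.23 M, 0.55 M and 1.6 M, and a reading carries 2 percentage points. The other part fails: reckoned towards 100 %, the constant of the dawn run is 0.0162 min⁻¹ between 20.0 min and 30.0 min, but 0.00859 min⁻¹ between 30.0 min and 50.0 min. So the dawn curve aims lower, and I want its end before its speed.

My first way doesn't need the moment the clock starts. I let the gap to the plateau shrink by a fixed factor per step of 10.0 min. The dawn run gains 10 points in one step and 9 points in the next two, which gives a factor of 0.572. That leaves a gap of 4.4 points at 50.0 min, so the plateau share P, the ultimate yield of target in percent of the charge, reads 56.4 %.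

My second way starts the clock at zero and lets the gap shrink equally from zero to 25.0 min and from there to 50.0 min. This gives 62.8 % in the midnight run and 72.2 % in the winter run, both above P. The two ways part, so I test the second: its winter curve puts 8.14 % at 4.00 min, where the reading is 0 %. In the winter run target comes after a lag, so the zero clock is the one that cheats.

I keep P, with the scatter of its readings. By the same factor the gap reckons to 0.47 points at 1.5 h, so I commit to P times the charge: 0.113 M, 0.226 M, 0.451 M and 0.846 M.

The forecast, made from the same runs, gives 0.116 M, 0.232 M, 0.464 M and 0.87 M, a row that rises all the way and stands above mine, on this ground: “That gives 0.58 times each charge”.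

The flask gives 0.106 M, 0.213 M, 0.425 M and 0.797 M, a row that rises all the way.

    starting material ⇌ intermediate A (K = 30.0, k = 0.00170 s⁻¹)
    intermediate A → intermediate B (k = 8.80 × 10⁻⁴ s⁻¹)
    intermediate B → side product (k = 5.50 × 10⁻⁴ s⁻¹)
    intermediate A → intermediate C (k = 0.00110 s⁻¹)
    intermediate C → target (k = 0.0110 s⁻¹)
    starting material → intermediate B (k = 7.30 × 10⁻⁵ s⁻¹)
    solid substrate ⇌ starting material, rate k7*(cs7 - [starting material]) while solid is left; crystals form when [starting material] > cs7 (solubility = 1.20 M, k = 0.0140 s⁻¹)

In Tuesday's flask, counting turnover up to 1.5 h, the dissolving of solid substrate reaches the midpoint of its turnover by 0.104 min, and the making of intermediate A from starting material has 99 % of its turnover behind it at 0.750 h, while the loss of intermediate A to intermediate C reaches its midpoint by 0.253 h. In Tuesday's flask, from 0.750 h to 1.50 h, target goes from 50.6 % to 53.2 % of the charge, while side product goes from 26.7 % to 42.0 %. P gave 0.113 M for Tuesday's against 0.106 M, and 0.846 M for Wednesday's against 0.797 M. At 15.0 h Wednesday's flask holds target at 53.2 % of the charge and side product at 46.8 %.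

(Readings and results were computed for an exercise; the scatter is artificial.)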